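**Plan**
Retrosynthesis: (1) cut the flavone C3–flavan C8 bond (Suzuki coupling of a 3-iodoflavone with a flavan-8-boronate); (2) in the flavan, cut C3–C4 of ring C after adding a hydroxyl back at C4, a pinacol retron that opens to a dialdehyde; (3) cut O1–C2 (Mitsunobu ether from a salicylaldehyde and a mandelate).
Enabling feature: C3 (the carbinol carbon) and C4 (benzylic, on ring A, ortho/para to O1, O5 and O7) are both natural carbonyl carbons of like polarity. Reductive coupling joins them, and a surplus hydroxyl at C4 is uniquely easy to remove again by ionization.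
Forward order: ring-B mandelate → aryl ether (O1–C2) → dialdehyde → ring C closed by C3–C4 coupling → 4-deoxygenation → C8 bromination and borylation → union with the separately made 3-iodoflavone → global debenzylation.
Stereochemistry: C2 comes from an asymmetric transfer hydrogenation (S), inverted to R in the Mitsunobu step; C3 (S, 2,3-trans) is set from C2 in the ring closure; C4 is a temporary centre.

Key step: step 7

Assumption: the structure defines only C2 and C3 of the flavan; the sense of the hindered flavone C3–flavan C8 axis is not specified and is not controlled.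

**Route**

Step 1
Reactants: 1 2,4,6-trihydroxybenzaldehyde
Product: 2 2,4-bis(benzyloxy)-6-hydroxybenzaldehyde
Conditions: BnBr (2.05 equiv), K2CO3 (2.2 equiv), DMF, 0 °C to rt
Reagents that add atoms: benzyl bromide, BrCc1ccccc1
Why: Williamson etherification; the last hydroxyl is hydrogen-bonded to the formyl group and is the least nucleophilic, so two equivalents of halide should stop at the dibenzyl ether with the chelated phenol free.

Step 2
Reactants: 3 1-(benzyloxy)-4-bromobenzene; 4 dimethyl oxalate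
Product: 6 methyl 2-[4-(benzyloxy)phenyl]-2-oxoacetate, via [4-(benzyloxy)phenyl]magnesium bromide 5 (not isolated)
Conditions: Mg, THF, rt; then added to 4 (2 equiv), THF, −78 °C; aqueous work-up
Reagents that add atoms: none
Why: Grignard mono-addition to an oxalate diester; inverse addition at low temperature keeps the magnesium hemiketal intact until work-up, so the keto ester is not attacked a second time.

Step 3
Reactants: 6 methyl 2-[4-(benzyloxy)phenyl]-2-oxoacetate
Product: 7 methyl (S)-2-[4-(benzyloxy)phenyl]-2-hydroxyacetate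
Conditions: RuCl(p-cymene)[(R,R)-TsDPEN] (1 mol %), HCO2H/Et3N (5:2), DMF, rt
Reagents that add atoms: none
Why: Noyori asymmetric transfer hydrogenation of an aryl α-keto ester; with the (R,R)-diamine ligand the usual aryl/η6-arene CH–π contact should direct hydride to the face that gives the (S)-hydroxy ester, and crystallization can raise its enantiopurity.

Step 4
Reactants: 2 2,4-bis(benzyloxy)-6-hydroxybenzaldehyde; 7 methyl (S)-2-[4-(benzyloxy)phenyl]-2-hydroxyacetate
Product: 8 methyl (R)-2-[3,5-bis(benzyloxy)-2-formylphenoxy]-2-[4-(benzyloxy)phenyl]acetate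
Conditions: PPh3, DIAD, THF, 0 °C to rt
Reagents that add atoms: none
Why: Mitsunobu etherification of an α-hydroxy ester with an acidic phenol, an SN2 displacement that inverts the carbinol centre (S to R) and so fixes C2 of the flavan; the α-ester group disfavours ionization of the 4-alkoxybenzylic centre.

Step 5
Reactants: 8 methyl (R)-2-[3,5-bis(benzyloxy)-2-formylphenoxy]-2-[4-(benzyloxy)phenyl]acetate
Product: 9 (R)-2-[3,5-bis(benzyloxy)-2-(hydroxymethyl)phenoxy]-2-[4-(benzyloxy)phenyl]ethan-1-ol
Conditions: LiBH4 (3 equiv), THF, 0 °C to rt; neutral aqueous work-up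
Reagents that add atoms: none
Why: borohydride reduction of both the aldehyde and the activated α-aryloxy ester to primary alcohols under non-basic conditions, which should leave the stereocentre untouched.

Step 6
Reactants: 9 (R)-2-[3,5-bis(benzyloxy)-2-(hydroxymethyl)phenoxy]-2-[4-(benzyloxy)phenyl]ethan-1-ol
Product: 10 (R)-2-[3,5-bis(benzyloxy)-2-formylphenoxy]-2-[4-(benzyloxy)phenyl]acetaldehyde
Conditions: Dess–Martin periodinane (2.5 equiv), NaHCO3 (6 equiv), CH2Cl2, 0 °C; used crude at once
Reagents that add atoms: none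
Why: Dess–Martin oxidation of both primary alcohols in a buffered, non-basic medium, which should avoid enolization of the α-aryloxy aldehyde and ionization of the electron-rich benzylic alcohol.

Step 7
Reactants: 10 (R)-2-[3,5-bis(benzyloxy)-2-formylphenoxy]-2-[4-(benzyloxy)phenyl]acetaldehyde
Product: 12 (2R,3S,4S)-5,7-bis(benzyloxy)-2-[4-(benzyloxy)phenyl]chromane-3,4-diol, via aryl ketyl radical anion 11 (not isolated)
Conditions: SmI2 (2.5 equiv, 0.1 M in THF), slow addition of 10 (final 0.01 M), THF, −78 to −40 °C; neutral aqueous work-up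
Reagents that add atoms: none
Why: Electron transfer from divalent samarium to the conjugated ring-A aldehyde gives the samarium-bound ketyl 11, in which C4 has changed from acceptor to donor; this radical adds to the samarium-coordinated C3 aldehyde, and a second electron transfer gives the cyclic diolate of trivalent samarium, protonated on work-up. The closest known reaction type is the SmI2-mediated intramolecular pinacol coupling of 1,6-dialdehydes to cis-cyclohexane-1,2-diols. Ring C is closed by a 6-exo-trig attack of the C4 ketyl carbon on the C3 carbonyl carbon, the other ring atoms (C4a, C8a, O1, C2) being already in place. C3 is controlled by C2: in the chair-like, samarium-bridged transition state the 2-aryl group is pseudo-equatorial and the C3–O bond lies anti to the O1–C2 bond, which puts the new 3-oxygen equatorial and trans to the aryl group (3S); C4 follows C3 through chelation of both oxygens on samarium (cis-diol, the 4-oxygen pseudo-axial away from the peri 5-benzyloxy group) and is erased in step 8. The step needs the first electron to enter the aryl aldehyde and not the α-aryloxy aldehyde, whose ketyl could expel the ring-A phenoxide, and needs cyclization to outrun intermolecular coupling; conjugation of the C4 carbonyl with ring A, the absence of HMPA and proton donors, low temperature and high dilution should secure this, and the cold neutral medium protects the C2 stereocentre.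

Step 8
Reactants: 12 (2R,3S,4S)-5,7-bis(benzyloxy)-2-[4-(benzyloxy)phenyl]chromane-3,4-diol
Product: 14 (2R,3S)-5,7-bis(benzyloxy)-2-[4-(benzyloxy)phenyl]chroman-3-ol, via C4 benzylic cation 13 (not isolated)
Conditions: Et3SiH (10 equiv), CF3CO2H (3 equiv), CH2Cl2 (0.02 M), −40 to 0 °C; aqueous NaHCO3 work-up
Reagents that add atoms: none
Why: ionic hydrogenation; only the 4-hydroxyl sits on a carbon benzylic to ring A and ortho/para to O1, O5 and O7, so it alone ionizes and the cation takes hydride from the silane, while the 3-hydroxyl and both stereocentres stay.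

Step 9
Reactants: 14 (2R,3S)-5,7-bis(benzyloxy)-2-[4-(benzyloxy)phenyl]chroman-3-ol
Product: 15 (2R,3S)-3,5,7-tris(benzyloxy)-2-[4-(benzyloxy)phenyl]chromane
Conditions: NaH (1.5 equiv), BnBr (1.3 equiv), Bu4NI (cat.), DMF, 0 °C to rt
Reagents that add atoms: benzyl bromide, BrCc1ccccc1
Why: Williamson etherification of the secondary alcohol, which removes the only acidic hydrogen before the halogen–lithium exchange and installs a group that leaves with the others at the end.

Step 10
Reactants: 15 (2R,3S)-3,5,7-tris(benzyloxy)-2-[4-(benzyloxy)phenyl]chromane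
Product: 16 (2R,3S)-3,5,7-tris(benzyloxy)-2-[4-(benzyloxy)phenyl]-8-bromochromane
Conditions: NBS (1.0 equiv), CH2Cl2, −78 °C to rt
Reagents that add atoms: N-bromosuccinimide, O=C1CCC(=O)N1Br
Why: electrophilic aromatic bromination of the phloroglucinol-type ring A, which in benzylated flavan-3-ols goes to C8 in preference to C6 and to the much less activated ring B.

Step 11
Reactants: 16 (2R,3S)-3,5,7-tris(benzyloxy)-2-[4-(benzyloxy)phenyl]-8-bromochromane
Product: 18 2-{(2R,3S)-3,5,7-tris(benzyloxy)-2-[4-(benzyloxy)phenyl]chroman-8-yl}-4,4,5,5-tetramethyl-1,3,2-dioxaborolane, via 8-lithio flavan 17 (not isolated)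
Conditions: n-BuLi (1.1 equiv), THF, −78 °C; then i-PrOBpin (2 equiv), −78 °C to rt; H2O
Reagents that add atoms: 2-isopropoxy-4,4,5,5-tetramethyl-1,3,2-dioxaborolane, CC(C)OB1OC(C)(C)C(C)(C)O1
Why: bromine–lithium exchange followed by borylation of the aryllithium; at −78 °C the exchange is faster than deprotonation of the benzyl ethers, and the pinacol ester should resist protodeboronation better than the free 2,6-dioxygenated boronic acid.

Step 12
Reactants: 19 apigenin
Product: 20 5,7-bis(benzyloxy)-2-[4-(benzyloxy)phenyl]-4H-chromen-4-one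
Conditions: BnBr (4 equiv), K2CO3 (5 equiv), DMF, 80 °C
Reagents that add atoms: benzyl bromide, BrCc1ccccc1
Why: Williamson etherification; heat and excess halide are needed to alkylate the chelated 5-hydroxyl as well.

Step 13
Reactants: 20 5,7-bis(benzyloxy)-2-[4-(benzyloxy)phenyl]-4H-chromen-4-one
Product: 22 5,7-bis(benzyloxy)-2-[4-(benzyloxy)phenyl]-3-iodo-4H-chromen-4-one, via 3-lithioflavone 21 (not isolated)
Conditions: LiN(i-Pr)2 (1.3 equiv), THF, −78 °C; then I2 (1.1 equiv), −78 °C to rt
Reagents that add atoms: iodine, II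
Why: directed lithiation of the flavone at C3, the only vinylic hydrogen and the one next to the carbonyl oxygen, followed by iodinolysis; this avoids electrophilic iodination, which would attack ring A.

Step 14
Reactants: 18 2-{(2R,3S)-3,5,7-tris(benzyloxy)-2-[4-(benzyloxy)phenyl]chroman-8-yl}-4,4,5,5-tetramethyl-1,3,2-dioxaborolane; 22 5,7-bis(benzyloxy)-2-[4-(benzyloxy)phenyl]-3-iodo-4H-chromen-4-one
Product: 23 5,7-bis(benzyloxy)-2-[4-(benzyloxy)phenyl]-3-{(2R,3S)-3,5,7-tris(benzyloxy)-2-[4-(benzyloxy)phenyl]chroman-8-yl}-4H-chromen-4-one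
Conditions: Pd(OAc)2 (10 mol %), SPhos (20 mol %), K3PO4 (3 equiv), toluene/H2O (10:1), 90 °C
Reagents that add atoms: none
Why: Suzuki–Miyaura coupling of an α-iodoenone-type halide, which adds readily to zerovalent palladium, with a hindered aryl boronate; the dialkylbiarylphosphine is chosen because it speeds transmetalation and reductive elimination in couplings that create four ortho substituents.

Step 15
Reactants: 23 5,7-bis(benzyloxy)-2-[4-(benzyloxy)phenyl]-3-{(2R,3S)-3,5,7-tris(benzyloxy)-2-[4-(benzyloxy)phenyl]chroman-8-yl}-4H-chromen-4-one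
Product: 24 wikstrol A
Conditions: H2 (1 atm), Pd(OH)2/C (20 wt %), THF/MeOH (1:1), rt
Reagents that add atoms: none
Why: hydrogenolysis of the six aryl benzyl ethers and the one alkyl benzyl ether; the tetrasubstituted C2=C3 bond of the flavone and the benzylic C2–O1 bond of the flavan should survive these conditions, as they do in flavone and catechin chemistry.

**Compound list**

1 | 2,4,6-trihydroxybenzaldehyde | O=Cc1c(O)cc(O)cc1O | starting material
2 | 2,4-bis(benzyloxy)-6-hydroxybenzaldehyde | O=Cc1c(O)cc(OCc2ccccc2)cc1OCc1ccccc1 | intermediate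
3 | 1-(benzyloxy)-4-bromobenzene | Brc1ccc(OCc2ccccc2)cc1 | starting material
4 | dimethyl oxalate | COC(=O)C(=O)OC | starting material
5 | [4-(benzyloxy)phenyl]magnesium bromide | Br[Mg]c1ccc(OCc2ccccc2)cc1 | intermediate
6 | methyl 2-[4-(benzyloxy)phenyl]-2-oxoacetate | COC(=O)C(=O)c1ccc(OCc2ccccc2)cc1 | intermediate
7 | methyl (S)-2-[4-(benzyloxy)phenyl]-2-hydroxyacetate | O[C@@H](c1ccc(OCc2ccccc2)cc1)C(=O)OC | intermediate
8 | methyl (R)-2-[3,5-bis(benzyloxy)-2-formylphenoxy]-2-[4-(benzyloxy)phenyl]acetate | O=Cc1c(OCc2ccccc2)cc(OCc2ccccc2)cc1O[C@H](c1ccc(OCc2ccccc2)cc1)C(=O)OC | intermediate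
9 | (R)-2-[3,5-bis(benzyloxy)-2-(hydroxymethyl)phenoxy]-2-[4-(benzyloxy)phenyl]ethan-1-ol | OCc1c(OCc2ccccc2)cc(OCc2ccccc2)cc1O[C@H](c1ccc(OCc2ccccc2)cc1)CO | intermediate
10 | (R)-2-[3,5-bis(benzyloxy)-2-formylphenoxy]-2-[4-(benzyloxy)phenyl]acetaldehyde | O=Cc1c(OCc2ccccc2)cc(OCc2ccccc2)cc1O[C@H](c1ccc(OCc2ccccc2)cc1)C=O | intermediate
11 | aryl ketyl radical anion of 10 at the ring-A aldehyde (samarium-bound) | [O-][CH]c1c(OCc2ccccc2)cc(OCc2ccccc2)cc1O[C@H](c1ccc(OCc2ccccc2)cc1)C=O | intermediate
12 | (2R,3S,4S)-5,7-bis(benzyloxy)-2-[4-(benzyloxy)phenyl]chromane-3,4-diol (2,3-trans-3,4-cis) | O(Cc1ccccc1)c1cc(OCc2ccccc2)c2c(c1)O[C@H](c1ccc(OCc3ccccc3)cc1)[C@@H](O)[C@H]2O | intermediate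
13 | (2R,3S)-5,7-bis(benzyloxy)-2-[4-(benzyloxy)phenyl]-3-hydroxychroman-4-ylium (C4 benzylic cation) | O(Cc1ccccc1)c1cc(OCc2ccccc2)c2c(c1)O[C@H](c1ccc(OCc3ccccc3)cc1)[C@@H](O)[CH+]2 | intermediate
14 | (2R,3S)-5,7-bis(benzyloxy)-2-[4-(benzyloxy)phenyl]chroman-3-ol (tri-O-benzylafzelechin) | O(Cc1ccccc1)c1cc(OCc2ccccc2)c2c(c1)O[C@H](c1ccc(OCc3ccccc3)cc1)[C@@H](O)C2 | intermediate
15 | (2R,3S)-3,5,7-tris(benzyloxy)-2-[4-(benzyloxy)phenyl]chromane | O(Cc1ccccc1)c1cc(OCc2ccccc2)c2c(c1)O[C@H](c1ccc(OCc3ccccc3)cc1)[C@@H](OCc1ccccc1)C2 | intermediate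
16 | (2R,3S)-3,5,7-tris(benzyloxy)-2-[4-(benzyloxy)phenyl]-8-bromochromane | O(Cc1ccccc1)c1cc(OCc2ccccc2)c2c(c1Br)O[C@H](c1ccc(OCc3ccccc3)cc1)[C@@H](OCc1ccccc1)C2 | intermediate
17 | (2R,3S)-3,5,7-tris(benzyloxy)-2-[4-(benzyloxy)phenyl]chroman-8-yllithium | O(Cc1ccccc1)c1cc(OCc2ccccc2)c2c(c1[Li])O[C@H](c1ccc(OCc3ccccc3)cc1)[C@@H](OCc1ccccc1)C2 | intermediate
18 | 2-{(2R,3S)-3,5,7-tris(benzyloxy)-2-[4-(benzyloxy)phenyl]chroman-8-yl}-4,4,5,5-tetramethyl-1,3,2-dioxaborolane | O(Cc1ccccc1)c1cc(OCc2ccccc2)c2c(c1B4OC(C)(C)C(C)(C)O4)O[C@H](c1ccc(OCc3ccccc3)cc1)[C@@H](OCc1ccccc1)C2 | intermediate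
19 | apigenin (5,7-dihydroxy-2-(4-hydroxyphenyl)-4H-chromen-4-one) | O=c1cc(-c2ccc(O)cc2)oc2cc(O)cc(O)c12 | starting material
20 | 5,7-bis(benzyloxy)-2-[4-(benzyloxy)phenyl]-4H-chromen-4-one | O=c1cc(-c2ccc(OCc3ccccc3)cc2)oc2cc(OCc3ccccc3)cc(OCc3ccccc3)c12 | intermediate
21 | {5,7-bis(benzyloxy)-2-[4-(benzyloxy)phenyl]-4-oxo-4H-chromen-3-yl}lithium | O=c1c([Li])c(-c2ccc(OCc3ccccc3)cc2)oc2cc(OCc3ccccc3)cc(OCc3ccccc3)c12 | intermediate
22 | 5,7-bis(benzyloxy)-2-[4-(benzyloxy)phenyl]-3-iodo-4H-chromen-4-one | O=c1c(I)c(-c2ccc(OCc3ccccc3)cc2)oc2cc(OCc3ccccc3)cc(OCc3ccccc3)c12 | intermediate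
23 | 5,7-bis(benzyloxy)-2-[4-(benzyloxy)phenyl]-3-{(2R,3S)-3,5,7-tris(benzyloxy)-2-[4-(benzyloxy)phenyl]chroman-8-yl}-4H-chromen-4-one (hepta-O-benzyl wikstrol A) | O=c1c(-c2c(OCc4ccccc4)cc(OCc4ccccc4)c3c2O[C@H](c2ccc(OCc4ccccc4)cc2)[C@@H](OCc2ccccc2)C3)c(-c2ccc(OCc3ccccc3)cc2)oc2cc(OCc3ccccc3)cc(OCc3ccccc3)c12 | intermediate
24 | wikstrol A | O=c1c(-c2c(O)cc(O)c3c2O[C@H](c2ccc(O)cc2)[C@@H](O)C3)c(-c2ccc(O)cc2)oc2cc(O)cc(O)c12 | target

**Summary**

Total step count: 15. Longest linear sequence: 12 steps (steps 2–11, 14 and 15, from 3 and 4).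

Steps most likely to fail:

1. Step 7. The first electron may enter the α-aryloxy aldehyde instead of the aryl aldehyde, so that the ketyl at C3 expels the ring-A phenoxide (reductive C–O cleavage); intermolecular coupling or poor 2,3-facial selectivity are further risks. Fallback: from 10, non-basic Takai–Lombardo bis-methylenation (Zn, CH2Br2, TiCl4, THF, 0 °C to rt) would give the diene 1,5-bis(benzyloxy)-3-{[(1S)-1-[4-(benzyloxy)phenyl]prop-2-en-1-yl]oxy}-2-ethenylbenzene F1. Ring-closing metathesis (second-generation Grubbs catalyst, RuCl2(=CHPh)(PCy3)(H2IMes), CH2Cl2, 40 °C) then makes the same C3–C4 connection as a double bond and gives (2S)-5,7-bis(benzyloxy)-2-[4-(benzyloxy)phenyl]-2H-chromene F2. Hydroboration–oxidation (BH3·THF, 0 °C; then NaOH, H2O2) anti to the 2-aryl group places the hydroxyl on C3 trans to it and returns to the route at 14.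

2. Step 14. Protodeboronation of the 2,6-dioxygenated aryl boronate may outrun a slow transmetalation at two doubly flanked carbons. Fallback: reverse the roles of the partners and avoid boron. 20 is lithiated as in step 13 (via 21) and treated with ZnCl2 to give {5,7-bis(benzyloxy)-2-[4-(benzyloxy)phenyl]-4-oxo-4H-chromen-3-yl}zinc chloride F3. Negishi coupling of F3 with bromide 16 (Pd2(dba)3, RuPhos, THF, 65 °C) comes back to the route at 23.

3. Step 8. The C4 cation may be captured by ring A of a second molecule (oligomerization), or a 1,2-hydride shift from C3 (pinacol-type rearrangement) may compete with hydride transfer from the silane. Fallback: radical instead of cationic deoxygenation. 12 with 1,1'-thiocarbonyldiimidazole (toluene, 80 °C) would give the cis-fused 3,4-O-thiocarbonyl derivative (cyclic thionocarbonate) of 12 F4. Bu3SnH with AIBN (toluene, 100 °C) cleaves the benzylic C4–O bond selectively, through the more stabilized radical, to the 3-O-[(tributylstannylsulfanyl)carbonyl] derivative of 14 F5. Hydrolysis of F5 during work-up (K2CO3, MeOH/H2O) returns to the route at 14.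

**Further compounds**

F1 | step 7 | 1,5-bis(benzyloxy)-3-{[(1S)-1-[4-(benzyloxy)phenyl]prop-2-en-1-yl]oxy}-2-ethenylbenzene | C=Cc1c(OCc2ccccc2)cc(OCc2ccccc2)cc1O[C@H](c1ccc(OCc2ccccc2)cc1)C=C
F2 | step 7 | (2S)-5,7-bis(benzyloxy)-2-[4-(benzyloxy)phenyl]-2H-chromene | O(Cc1ccccc1)c1cc(OCc2ccccc2)c2c(c1)O[C@H](c1ccc(OCc3ccccc3)cc1)C=C2
F3 | step 14 | {5,7-bis(benzyloxy)-2-[4-(benzyloxy)phenyl]-4-oxo-4H-chromen-3-yl}zinc chloride | O=c1c([Zn]Cl)c(-c2ccc(OCc3ccccc3)cc2)oc2cc(OCc3ccccc3)cc(OCc3ccccc3)c12
F4 | step 8 | cis-fused 3,4-O-thiocarbonyl derivative (cyclic thionocarbonate) of 12 | O(Cc1ccccc1)c1cc(OCc2ccccc2)c2c(c1)O[C@H](c1ccc(OCc3ccccc3)cc1)[C@H]3OC(=S)O[C@@H]23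
F5 | step 8 | 3-O-[(tributylstannylsulfanyl)carbonyl] derivative of 14 | O(Cc1ccccc1)c1cc(OCc2ccccc2)c2c(c1)O[C@H](c1ccc(OCc3ccccc3)cc1)[C@@H](OC(=O)S[Sn](CCCC)(CCCC)CCCC)C2
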